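**Plan**

1. The target is an achiral octamer with rings lettered A (3,5-dihydroxyphenyl end) to H (2,4,6-trihydroxyphenyl end). Rings B, D and F each carry the oxygen of the previous ring at C1, the oxygen of the next ring at C2, H at C3 and OH at C4 to C6. That pattern is an aryloxyacetylene (C2–C3) inserted into a four-carbon squarate unit (C4–C5–C6–C1).
2. Retrosynthesis: after global O-demethylation, ring F is cut at C3–C4 and C1–C2 (cyclobutenone plus ynol ether), then ring D and ring B in the same way. Each cyclobutenone is cut at its aryl-O–squarate bond, each ynol ether at its O–C(sp) bond, and the G–O–H ether by an Ullmann disconnection.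
3. Forward: the ring A cyclobutenone and the ring C ynol ether close ring B. O-methylation, debenzylation and loading of the freed ring C phenol on a chlorosquarate give the next cyclobutenone. The cycle is repeated to close ring D and then ring F, the last ynol ether already carrying rings G and H. BBr3 then frees all twenty hydroxyls.
4. Stereochemistry: the target has no stereocentre. The one sp3 carbon of each cyclobutenone is racemic and becomes aromatic C5.

Key step: step 10

Remark on the chemistry: in the names of the larger intermediates, rings B, D, F are numbered as in line 1 of the plan. Rings C, E, G carry the oxygen of the previous ring at C1, methoxy groups at C2 and C6, and the next oxygen at C4.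

**Route**

Step 1
Reactants: 1 squaric acid (3,4-dihydroxycyclobut-3-ene-1,2-dione)
Product: 2 squaryl dichloride (3,4-dichlorocyclobut-3-ene-1,2-dione)
Conditions: (COCl)2 (2.2 equiv), DMF (cat.), CH2Cl2, rt to 40 °C
Reagents that add atoms: oxalyl chloride, ClC(=O)C(=O)Cl
Why: Vilsmeier-type chlorination of the two vinylogous carboxylic acid OH groups (acid chloride formation) is the standard preparation of squaryl dichloride.

Step 2
Reactants: 2 squaryl dichloride
Product: 3 3-chloro-4-methoxycyclobut-3-ene-1,2-dione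
Conditions: MeOH (1.0 equiv), CH2Cl2, −20 °C to rt, N2 sweep
Reagents that add atoms: methanol, CO
Why: Vinylogous acyl substitution (addition–elimination) with one equivalent of alcohol should stop at the ester chloride, because the first methoxy group turns the remaining C–Cl carbon into a less electrophilic vinylogous ester position.

Step 3
Reactants: 3 3-chloro-4-methoxycyclobut-3-ene-1,2-dione; 4 3,5-dimethoxyphenol
Product: 5 3-(3,5-dimethoxyphenoxy)-4-methoxycyclobut-3-ene-1,2-dione
Conditions: i-Pr2NEt (1.1 equiv), CH2Cl2, −40 to 0 °C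
Reagents that add atoms: none
Why: Vinylogous O-acylation of a phenoxide by an acid chloride equivalent (addition–elimination) should be clean because chloride leaves far more readily than methoxide, and base at low temperature should keep the electron-rich arene from reacting through carbon.

Step 4
Reactants: 5 3-(3,5-dimethoxyphenoxy)-4-methoxycyclobut-3-ene-1,2-dione
Product: 6 2-(3,5-dimethoxyphenoxy)-4-hydroxy-3-methoxycyclobut-2-en-1-one (racemic)
Conditions: LiAlH(O-t-Bu)3 (1.05 equiv), THF, −78 °C; then pH 7 buffer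
Reagents that add atoms: none
Why: 1,2-Reduction of a squarate carbonyl by a bulky alkoxyaluminium hydride, known for dialkyl squarates, should occur at the carbonyl next to C–OMe, which is conjugated to the weaker donor OAr and is therefore the more electrophilic one; the new carbinol centre is racemic and is erased later.

Step 5
Reactants: 6 2-(3,5-dimethoxyphenoxy)-4-hydroxy-3-methoxycyclobut-2-en-1-one
Product: 7 2-(3,5-dimethoxyphenoxy)-3,4-dimethoxycyclobut-2-en-1-one (racemic)
Conditions: MeI (5 equiv), Ag2O (1.5 equiv), CH2Cl2, rt, dark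
Reagents that add atoms: iodomethane, CI
Why: Purdie methylation (Ag2O/MeI) should etherify the secondary alcohol without a free alkoxide, which avoids base-induced opening of the strained hydroxycyclobutenone.

Step 6
Reactants: 8 2,6-dimethoxy-1,4-benzoquinone
Product: 9 2,6-dimethoxybenzene-1,4-diol
Conditions: Na2S2O4, EtOAc/H2O, rt, Ar
Reagents that add atoms: none
Why: Dithionite reduction of a quinone to its hydroquinone is routine.

Step 7
Reactants: 9 2,6-dimethoxybenzene-1,4-diol
Product: 10 4-(benzyloxy)-2,6-dimethoxyphenol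
Conditions: BnBr (1.0 equiv), K2CO3 (1.0 equiv), DMF, rt, Ar
Reagents that add atoms: benzyl bromide, BrCc1ccccc1
Why: Williamson etherification should take place at the 4-OH, which is unhindered and the more acidic of the two, whereas the 1-OH is flanked by two methoxy groups.

Step 8
Reactants: 10 4-(benzyloxy)-2,6-dimethoxyphenol; 11 trichloroethylene
Product: 12 5-(benzyloxy)-2-{[(E)-1,2-dichloroethenyl]oxy}-1,3-dimethoxybenzene
Conditions: K2CO3, DMF, 70 °C
Reagents that add atoms: none
Why: Base-mediated dichlorovinylation of a phenol by trichloroethylene (net vinylic substitution) is the established first stage of the Greene ynol ether synthesis and tolerates ortho,ortho-disubstituted phenols.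

Step 9
Reactants: 12 5-(benzyloxy)-2-{[(E)-1,2-dichloroethenyl]oxy}-1,3-dimethoxybenzene
Product: 15 5-(benzyloxy)-2-(ethynyloxy)-1,3-dimethoxybenzene, via chloroalkyne 13 (not isolated), via lithium acetylide 14 (not isolated)
Conditions: n-BuLi (2.2 equiv), THF, −78 to −60 °C; then H2O
Reagents that add atoms: none
Why: In the second stage of the Greene ynol ether synthesis, n-BuLi removes the vinylic proton with loss of LiCl to give chloroalkyne 13, chlorine–lithium exchange gives acetylide 14, and protonation gives the terminal aryl ynol ether, whose two ortho methoxy groups should slow its self-condensation.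

Step 10
Reactants: 7 2-(3,5-dimethoxyphenoxy)-3,4-dimethoxycyclobut-2-en-1-one; 15 5-(benzyloxy)-2-(ethynyloxy)-1,3-dimethoxybenzene
Product: 20 5-[4-(benzyloxy)-2,6-dimethoxyphenoxy]-4-(3,5-dimethoxyphenoxy)-2,3-dimethoxyphenol, via vinylketene 16 (not isolated), via vinylcyclobutenone 17 (not isolated), via dienylketene 18 (not isolated), via cyclohexadienone 19 (not isolated)
Conditions: PhMe (degassed), 110 °C, slow addition of 15 (1.5 equiv)
Reagents that add atoms: none
Why: This is a Danheiser benzannulation, the closest precedent being the union of cyclobutenones with alkoxy- and siloxyacetylenes. Heating should open 7 by a 4π electrocyclic reaction (the methoxy group on the sp3 carbon rotating outward) to vinylketene 16, whose ketene C=C adds ynol ether 15 in a [2+2] cycloaddition to give vinylcyclobutenone 17. A second 4π opening, in which the donor aryloxy group turns outward and the vinyl group inward, gives dienylketene 18. Ring B then closes by a thermal disrotatory 6π electrocyclisation between the ketene carbon (C4) and the methoxy-bearing terminus (C5) to give cyclohexadienone 19, which tautomerises to phenol 20. The regioselectivity needed is fixed in the [2+2] step: the oxygen lone pair makes the terminal CH carbon of 15 nucleophilic, so it bonds to the ketene carbonyl carbon (new C3–C4 bond) while the oxygen-bearing alkyne carbon bonds to the aryloxy-bearing ketene carbon (new C1–C2 bond), which puts H at C3 and the two aryl ethers on C1 and C2. No stereocentre survives, since the racemic sp3 carbon of 7 becomes aromatic C5.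

Step 11
Reactants: 20 5-[4-(benzyloxy)-2,6-dimethoxyphenoxy]-4-(3,5-dimethoxyphenoxy)-2,3-dimethoxyphenol
Product: 21 5-(benzyloxy)-2-[2-(3,5-dimethoxyphenoxy)-3,4,5-trimethoxyphenoxy]-1,3-dimethoxybenzene
Conditions: MeI, K2CO3, DMF, rt
Reagents that add atoms: iodomethane, CI
Why: Williamson methylation caps the ring B phenol, so that debenzylation will leave a single free phenol.

Step 12
Reactants: 21 5-(benzyloxy)-2-[2-(3,5-dimethoxyphenoxy)-3,4,5-trimethoxyphenoxy]-1,3-dimethoxybenzene
Product: 22 4-[2-(3,5-dimethoxyphenoxy)-3,4,5-trimethoxyphenoxy]-3,5-dimethoxyphenol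
Conditions: H2 (1 atm), Pd/C, EtOAc/MeOH, rt
Reagents that add atoms: none
Why: Hydrogenolysis of a benzyl ether over palladium on carbon leaves methyl and diaryl ethers untouched.

Step 13
Reactants: 22 4-[2-(3,5-dimethoxyphenoxy)-3,4,5-trimethoxyphenoxy]-3,5-dimethoxyphenol; 3 3-chloro-4-methoxycyclobut-3-ene-1,2-dione
Product: 23 3-{4-[2-(3,5-dimethoxyphenoxy)-3,4,5-trimethoxyphenoxy]-3,5-dimethoxyphenoxy}-4-methoxycyclobut-3-ene-1,2-dione
Conditions: i-Pr2NEt (1.1 equiv), CH2Cl2, −40 to 0 °C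
Reagents that add atoms: none
Why: The same vinylogous O-acylation (addition–elimination at the C–Cl carbon) as in step 3 should load the only free phenol on the squarate.

Step 14
Reactants: 23 methyl squarate ester of the A–C trimer
Product: 24 2-{4-[2-(3,5-dimethoxyphenoxy)-3,4,5-trimethoxyphenoxy]-3,5-dimethoxyphenoxy}-4-hydroxy-3-methoxycyclobut-2-en-1-one (racemic)
Conditions: LiAlH(O-t-Bu)3 (1.05 equiv), THF, −78 °C; then pH 7 buffer
Reagents that add atoms: none
Why: 1,2-Hydride reduction with the regiochemistry argued in step 4 should again reduce the carbonyl next to C–OMe; the carbinol centre is racemic and transient.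

Step 15
Reactants: 24 hydroxycyclobutenone of the A–C trimer
Product: 25 2-{4-[2-(3,5-dimethoxyphenoxy)-3,4,5-trimethoxyphenoxy]-3,5-dimethoxyphenoxy}-3,4-dimethoxycyclobut-2-en-1-one (racemic)
Conditions: MeI (5 equiv), Ag2O (1.5 equiv), CH2Cl2, rt, dark
Reagents that add atoms: iodomethane, CI
Why: Purdie methylation under non-basic conditions, as in step 5.

Step 16
Reactants: 25 cyclobutenone of the A–C trimer; 15 5-(benzyloxy)-2-(ethynyloxy)-1,3-dimethoxybenzene
Product: 30 pentamer phenol A–E (ring D 4-OH free; ring E 4-OBn; all other oxygens OMe), via vinylketene 26 (not isolated), via vinylcyclobutenone 27 (not isolated), via dienylketene 28 (not isolated), via cyclohexadienone 29 (not isolated)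
Conditions: PhMe (degassed), 110 °C, slow addition of 15 (1.5 equiv)
Reagents that add atoms: none
Why: The same Danheiser benzannulation cascade as in step 10 (4π opening, regioselective [2+2] addition of the ynol ether, 4π opening, 6π electrocyclisation, tautomerisation) should close ring D with the ring C oxygen at C1 and the ring E oxygen at C2.

Step 17
Reactants: 30 pentamer phenol A–E
Product: 31 pentamer A–E benzyl ether (ring D 4-OMe; ring E 4-OBn; all other oxygens OMe)
Conditions: MeI, K2CO3, DMF, rt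
Reagents that add atoms: iodomethane, CI
Why: Williamson methylation of the ring D phenol, as in step 11.

Step 18
Reactants: 31 pentamer A–E benzyl ether
Product: 32 pentamer phenol A–E (ring E 4-OH free; all other oxygens OMe)
Conditions: H2 (1 atm), Pd/C, EtOAc/MeOH, rt
Reagents that add atoms: none
Why: Benzyl ether hydrogenolysis over palladium on carbon, as in step 12.

Step 19
Reactants: 32 pentamer phenol A–E; 3 3-chloro-4-methoxycyclobut-3-ene-1,2-dione
Product: 33 methyl squarate ester of 32 (3-aryloxy-4-methoxycyclobut-3-ene-1,2-dione on the ring E 4-oxygen)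
Conditions: i-Pr2NEt (1.1 equiv), CH2Cl2, −40 to 0 °C
Reagents that add atoms: none
Why: Vinylogous O-acylation of the single phenol by the squarate ester chloride, as in step 3.

Step 20
Reactants: 33 methyl squarate ester of the pentamer
Product: 34 hydroxycyclobutenone of the pentamer (2-aryloxy-4-hydroxy-3-methoxycyclobut-2-en-1-one on the ring E 4-oxygen; racemic)
Conditions: LiAlH(O-t-Bu)3 (1.05 equiv), THF, −78 °C; then pH 7 buffer
Reagents that add atoms: none
Why: Regioselective 1,2-hydride reduction of the carbonyl next to C–OMe, as in step 4; the carbinol centre is racemic and transient.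

Step 21
Reactants: 34 hydroxycyclobutenone of the pentamer
Product: 35 cyclobutenone of the pentamer (2-aryloxy-3,4-dimethoxycyclobut-2-en-1-one on the ring E 4-oxygen; racemic)
Conditions: MeI (5 equiv), Ag2O (1.5 equiv), CH2Cl2, rt, dark
Reagents that add atoms: iodomethane, CI
Why: Purdie methylation under non-basic conditions, as in step 5.

Step 22
Reactants: 36 4-bromo-2,6-dimethoxyphenol
Product: 37 2-(benzyloxy)-5-bromo-1,3-dimethoxybenzene
Conditions: BnBr, K2CO3, DMF, 50 °C
Reagents that add atoms: benzyl bromide, BrCc1ccccc1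
Why: Williamson benzylation masks the ring G phenol that will later become the ynol ether oxygen.

Step 23
Reactants: 37 2-(benzyloxy)-5-bromo-1,3-dimethoxybenzene; 38 2,4,6-trimethoxyphenol
Product: 39 2-(benzyloxy)-1,3-dimethoxy-5-(2,4,6-trimethoxyphenoxy)benzene
Conditions: CuI (10 mol %), picolinic acid (20 mol %), K3PO4, DMSO, 100 °C
Reagents that add atoms: none
Why: Ullmann diaryl ether synthesis with the CuI/picolinic acid system is known to couple ortho,ortho-disubstituted phenols with electron-rich aryl halides, and the bromide here has no ortho substituent.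

Step 24
Reactants: 39 2-(benzyloxy)-1,3-dimethoxy-5-(2,4,6-trimethoxyphenoxy)benzene
Product: 40 2,6-dimethoxy-4-(2,4,6-trimethoxyphenoxy)phenol
Conditions: H2 (1 atm), Pd/C, EtOAc/MeOH, rt
Reagents that add atoms: none
Why: Benzyl ether hydrogenolysis over palladium on carbon frees the ring G phenol.

Step 25
Reactants: 40 2,6-dimethoxy-4-(2,4,6-trimethoxyphenoxy)phenol; 11 trichloroethylene
Product: 41 2-{[(E)-1,2-dichloroethenyl]oxy}-1,3-dimethoxy-5-(2,4,6-trimethoxyphenoxy)benzene
Conditions: K2CO3, DMF, 70 °C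
Reagents that add atoms: none
Why: Dichlorovinylation of the phenol by trichloroethylene (first stage of the Greene ynol ether synthesis), as in step 8.

Step 26
Reactants: 41 dichlorovinyl ether of the G–H unit
Product: 44 2-(ethynyloxy)-1,3-dimethoxy-5-(2,4,6-trimethoxyphenoxy)benzene, via chloroalkyne 42 (not isolated), via lithium acetylide 43 (not isolated)
Conditions: n-BuLi (2.2 equiv), THF, −78 to −60 °C; then H2O
Reagents that add atoms: none
Why: Second stage of the Greene ynol ether synthesis (elimination to chloroalkyne 42, chlorine–lithium exchange to acetylide 43, protonation), kept cold so that ring metalation of the methoxyarenes does not compete.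

Step 27
Reactants: 35 cyclobutenone of the pentamer; 44 2-(ethynyloxy)-1,3-dimethoxy-5-(2,4,6-trimethoxyphenoxy)benzene
Product: 49 octamer phenol A–H (ring F 4-OH free; all nineteen other oxygens OMe), via vinylketene 45 (not isolated), via vinylcyclobutenone 46 (not isolated), via dienylketene 47 (not isolated), via cyclohexadienone 48 (not isolated)
Conditions: PhMe (degassed), 110 °C, slow addition of 44 (1.5 equiv)
Reagents that add atoms: none
Why: The Danheiser benzannulation cascade of step 10 should close ring F with the ring E oxygen at C1 and the ring G oxygen at C2, the [2+2] regiochemistry again being set by the polarisation of the ynol ether.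

Step 28
Reactants: 49 octamer phenol A–H
Product: 50 CNP0319661.0 (octamer A–H with twenty free hydroxyls)
Conditions: BBr3 (40 equiv), CH2Cl2, −78 °C to rt; MeOH then H2O, Ar
Reagents that add atoms: none
Why: Lewis acid O-demethylation with BBr3 should cleave all nineteen aryl methyl ethers while the diaryl ether bonds stay inert, with work-up under argon to protect the polyphenol from oxidation.

**Compound list**

1 | squaric acid (3,4-dihydroxycyclobut-3-ene-1,2-dione) | O=C1C(=O)C(O)=C1O | starting material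
2 | squaryl dichloride (3,4-dichlorocyclobut-3-ene-1,2-dione) | O=C1C(=O)C(Cl)=C1Cl | intermediate
3 | 3-chloro-4-methoxycyclobut-3-ene-1,2-dione | COC1=C(Cl)C(=O)C1=O | intermediate
4 | 3,5-dimethoxyphenol | COc1cc(O)cc(OC)c1 | starting material
5 | 3-(3,5-dimethoxyphenoxy)-4-methoxycyclobut-3-ene-1,2-dione | COC1=C(Oc2cc(OC)cc(OC)c2)C(=O)C1=O | intermediate
6 | 2-(3,5-dimethoxyphenoxy)-4-hydroxy-3-methoxycyclobut-2-en-1-one (racemic) | O=C1C(Oc2cc(OC)cc(OC)c2)=C(OC)C1O | intermediate
7 | 2-(3,5-dimethoxyphenoxy)-3,4-dimethoxycyclobut-2-en-1-one (racemic) | O=C1C(Oc2cc(OC)cc(OC)c2)=C(OC)C1OC | intermediate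
8 | 2,6-dimethoxy-1,4-benzoquinone | COC1=CC(=O)C=C(OC)C1=O | starting material
9 | 2,6-dimethoxybenzene-1,4-diol | COc1cc(O)cc(OC)c1O | intermediate
10 | 4-(benzyloxy)-2,6-dimethoxyphenol | COc1cc(OCc2ccccc2)cc(OC)c1O | intermediate
11 | trichloroethylene | ClC=C(Cl)Cl | starting material
12 | 5-(benzyloxy)-2-{[(E)-1,2-dichloroethenyl]oxy}-1,3-dimethoxybenzene | Cl/C=C(/Cl)Oc1c(OC)cc(OCc2ccccc2)cc1OC | intermediate
13 | 5-(benzyloxy)-2-[(chloroethynyl)oxy]-1,3-dimethoxybenzene | ClC#COc1c(OC)cc(OCc2ccccc2)cc1OC | intermediate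
14 | lithium [4-(benzyloxy)-2,6-dimethoxyphenoxy]acetylide | [Li]C#COc1c(OC)cc(OCc2ccccc2)cc1OC | intermediate
15 | 5-(benzyloxy)-2-(ethynyloxy)-1,3-dimethoxybenzene | C#COc1c(OC)cc(OCc2ccccc2)cc1OC | intermediate
16 | (3Z)-2-(3,5-dimethoxyphenoxy)-3,4-dimethoxybuta-1,3-dien-1-one (vinylketene) | O=C=C(Oc1cc(OC)cc(OC)c1)/C(OC)=C/OC | intermediate
17 | 3-[4-(benzyloxy)-2,6-dimethoxyphenoxy]-4-[(Z)-1,2-dimethoxyethenyl]-4-(3,5-dimethoxyphenoxy)cyclobut-2-en-1-one (racemic) | O=C1C=C(Oc2c(OC)cc(OCc3ccccc3)cc2OC)C1(Oc2cc(OC)cc(OC)c2)/C(OC)=C/OC | intermediate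
18 | (3Z,5Z)-3-[4-(benzyloxy)-2,6-dimethoxyphenoxy]-4-(3,5-dimethoxyphenoxy)-5,6-dimethoxyhexa-1,3,5-trien-1-one (dienylketene) | O=C=C/C(Oc1c(OC)cc(OCc2ccccc2)cc1OC)=C(Oc1cc(OC)cc(OC)c1)\C(OC)=C\OC | intermediate
19 | 3-[4-(benzyloxy)-2,6-dimethoxyphenoxy]-4-(3,5-dimethoxyphenoxy)-5,6-dimethoxycyclohexa-2,4-dien-1-one (racemic) | O=C1C=C(Oc2c(OC)cc(OCc3ccccc3)cc2OC)C(Oc2cc(OC)cc(OC)c2)=C(OC)C1OC | intermediate
20 | 5-[4-(benzyloxy)-2,6-dimethoxyphenoxy]-4-(3,5-dimethoxyphenoxy)-2,3-dimethoxyphenol (trimer A–C, ring B 4-OH free) | COc1cc(OC)cc(Oc2c(Oc3c(OC)cc(OCc4ccccc4)cc3OC)cc(O)c(OC)c2OC)c1 | intermediate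
21 | 5-(benzyloxy)-2-[2-(3,5-dimethoxyphenoxy)-3,4,5-trimethoxyphenoxy]-1,3-dimethoxybenzene | COc1cc(OC)cc(Oc2c(Oc3c(OC)cc(OCc4ccccc4)cc3OC)cc(OC)c(OC)c2OC)c1 | intermediate
22 | 4-[2-(3,5-dimethoxyphenoxy)-3,4,5-trimethoxyphenoxy]-3,5-dimethoxyphenol | COc1cc(OC)cc(Oc2c(Oc3c(OC)cc(O)cc3OC)cc(OC)c(OC)c2OC)c1 | intermediate
23 | 3-{4-[2-(3,5-dimethoxyphenoxy)-3,4,5-trimethoxyphenoxy]-3,5-dimethoxyphenoxy}-4-methoxycyclobut-3-ene-1,2-dione | COc1cc(OC)cc(Oc2c(Oc3c(OC)cc(OC4=C(OC)C(=O)C4=O)cc3OC)cc(OC)c(OC)c2OC)c1 | intermediate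
24 | 2-{4-[2-(3,5-dimethoxyphenoxy)-3,4,5-trimethoxyphenoxy]-3,5-dimethoxyphenoxy}-4-hydroxy-3-methoxycyclobut-2-en-1-one (racemic) | COc1cc(OC)cc(Oc2c(Oc3c(OC)cc(OC4=C(OC)C(O)C4=O)cc3OC)cc(OC)c(OC)c2OC)c1 | intermediate
25 | 2-{4-[2-(3,5-dimethoxyphenoxy)-3,4,5-trimethoxyphenoxy]-3,5-dimethoxyphenoxy}-3,4-dimethoxycyclobut-2-en-1-one (racemic) | COc1cc(OC)cc(Oc2c(Oc3c(OC)cc(OC4=C(OC)C(OC)C4=O)cc3OC)cc(OC)c(OC)c2OC)c1 | intermediate
26 | vinylketene from 25 (as 16, with the A–C trimer aryloxy group in place of 3,5-dimethoxyphenoxy; 3Z) | O=C=C(Oc1cc(OC)c(Oc2cc(OC)c(OC)c(OC)c2Oc2cc(OC)cc(OC)c2)c(OC)c1)/C(OC)=C/OC | intermediate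
27 | vinylcyclobutenone from 26 and 15 (as 17, with the A–C trimer aryloxy group at the quaternary carbon; racemic) | O=C1C=C(Oc2c(OC)cc(OCc3ccccc3)cc2OC)C1(Oc2cc(OC)c(Oc3cc(OC)c(OC)c(OC)c3Oc3cc(OC)cc(OC)c3)c(OC)c2)/C(OC)=C/OC | intermediate
28 | dienylketene from 27 (as 18, with the A–C trimer aryloxy group at C4; 3Z,5Z) | O=C=C/C(Oc1c(OC)cc(OCc2ccccc2)cc1OC)=C(Oc1cc(OC)c(Oc2cc(OC)c(OC)c(OC)c2Oc2cc(OC)cc(OC)c2)c(OC)c1)\C(OC)=C\OC | intermediate
29 | cyclohexadienone from 28 (as 19, with the A–C trimer aryloxy group at C4; racemic) | O=C1C=C(Oc2c(OC)cc(OCc3ccccc3)cc2OC)C(Oc2cc(OC)c(Oc3cc(OC)c(OC)c(OC)c3Oc3cc(OC)cc(OC)c3)c(OC)c2)=C(OC)C1OC | intermediate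
30 | pentamer phenol A–E (ring D 4-OH free; ring E 4-OBn; all other oxygens OMe) | COc1cc(OC)cc(Oc2c(Oc3c(OC)cc(Oc4c(Oc5c(OC)cc(OCc6ccccc6)cc5OC)cc(O)c(OC)c4OC)cc3OC)cc(OC)c(OC)c2OC)c1 | intermediate
31 | pentamer A–E benzyl ether (ring D 4-OMe; ring E 4-OBn; all other oxygens OMe) | COc1cc(OC)cc(Oc2c(Oc3c(OC)cc(Oc4c(Oc5c(OC)cc(OCc6ccccc6)cc5OC)cc(OC)c(OC)c4OC)cc3OC)cc(OC)c(OC)c2OC)c1 | intermediate
32 | pentamer phenol A–E (ring E 4-OH free; all other oxygens OMe) | COc1cc(OC)cc(Oc2c(Oc3c(OC)cc(Oc4c(Oc5c(OC)cc(O)cc5OC)cc(OC)c(OC)c4OC)cc3OC)cc(OC)c(OC)c2OC)c1 | intermediate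
33 | methyl squarate ester of 32 (3-aryloxy-4-methoxycyclobut-3-ene-1,2-dione on the ring E 4-oxygen) | COc1cc(OC)cc(Oc2c(Oc3c(OC)cc(Oc4c(Oc5c(OC)cc(OC6=C(OC)C(=O)C6=O)cc5OC)cc(OC)c(OC)c4OC)cc3OC)cc(OC)c(OC)c2OC)c1 | intermediate
34 | hydroxycyclobutenone of the pentamer (2-aryloxy-4-hydroxy-3-methoxycyclobut-2-en-1-one on the ring E 4-oxygen; racemic) | COc1cc(OC)cc(Oc2c(Oc3c(OC)cc(Oc4c(Oc5c(OC)cc(OC6=C(OC)C(O)C6=O)cc5OC)cc(OC)c(OC)c4OC)cc3OC)cc(OC)c(OC)c2OC)c1 | intermediate
35 | cyclobutenone of the pentamer (2-aryloxy-3,4-dimethoxycyclobut-2-en-1-one on the ring E 4-oxygen; racemic) | COc1cc(OC)cc(Oc2c(Oc3c(OC)cc(Oc4c(Oc5c(OC)cc(OC6=C(OC)C(OC)C6=O)cc5OC)cc(OC)c(OC)c4OC)cc3OC)cc(OC)c(OC)c2OC)c1 | intermediate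
36 | 4-bromo-2,6-dimethoxyphenol | COc1cc(Br)cc(OC)c1O | starting material
37 | 2-(benzyloxy)-5-bromo-1,3-dimethoxybenzene | COc1cc(Br)cc(OC)c1OCc1ccccc1 | intermediate
38 | 2,4,6-trimethoxyphenol | COc1cc(OC)c(O)c(OC)c1 | starting material
39 | 2-(benzyloxy)-1,3-dimethoxy-5-(2,4,6-trimethoxyphenoxy)benzene | COc1cc(OC)c(Oc2cc(OC)c(OCc3ccccc3)c(OC)c2)c(OC)c1 | intermediate
40 | 2,6-dimethoxy-4-(2,4,6-trimethoxyphenoxy)phenol | COc1cc(OC)c(Oc2cc(OC)c(O)c(OC)c2)c(OC)c1 | intermediate
41 | 2-{[(E)-1,2-dichloroethenyl]oxy}-1,3-dimethoxy-5-(2,4,6-trimethoxyphenoxy)benzene | Cl/C=C(/Cl)Oc1c(OC)cc(Oc2c(OC)cc(OC)cc2OC)cc1OC | intermediate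
42 | 2-[(chloroethynyl)oxy]-1,3-dimethoxy-5-(2,4,6-trimethoxyphenoxy)benzene | ClC#COc1c(OC)cc(Oc2c(OC)cc(OC)cc2OC)cc1OC | intermediate
43 | lithium [2,6-dimethoxy-4-(2,4,6-trimethoxyphenoxy)phenoxy]acetylide | [Li]C#COc1c(OC)cc(Oc2c(OC)cc(OC)cc2OC)cc1OC | intermediate
44 | 2-(ethynyloxy)-1,3-dimethoxy-5-(2,4,6-trimethoxyphenoxy)benzene | C#COc1c(OC)cc(Oc2c(OC)cc(OC)cc2OC)cc1OC | intermediate
45 | vinylketene from 35 (as 16, with the A–E pentamer aryloxy group in place of 3,5-dimethoxyphenoxy; 3Z) | O=C=C(Oc1cc(OC)c(Oc2cc(OC)c(OC)c(OC)c2Oc2cc(OC)c(Oc3cc(OC)c(OC)c(OC)c3Oc3cc(OC)cc(OC)c3)c(OC)c2)c(OC)c1)/C(OC)=C/OC | intermediate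
46 | vinylcyclobutenone from 45 and 44 (G–H aryloxy group at C3, A–E pentamer aryloxy group at the quaternary carbon; racemic) | O=C1C=C(Oc2c(OC)cc(Oc3c(OC)cc(OC)cc3OC)cc2OC)C1(Oc2cc(OC)c(Oc3cc(OC)c(OC)c(OC)c3Oc3cc(OC)c(Oc4cc(OC)c(OC)c(OC)c4Oc4cc(OC)cc(OC)c4)c(OC)c3)c(OC)c2)/C(OC)=C/OC | intermediate
47 | dienylketene from 46 (G–H aryloxy group at C3, A–E pentamer aryloxy group at C4; 3Z,5Z) | O=C=C/C(Oc1c(OC)cc(Oc2c(OC)cc(OC)cc2OC)cc1OC)=C(Oc1cc(OC)c(Oc2cc(OC)c(OC)c(OC)c2Oc2cc(OC)c(Oc3cc(OC)c(OC)c(OC)c3Oc3cc(OC)cc(OC)c3)c(OC)c2)c(OC)c1)\C(OC)=C\OC | intermediate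
48 | cyclohexadienone from 47 (G–H aryloxy group at C3, A–E pentamer aryloxy group at C4, methoxy groups at C5 and C6; racemic) | O=C1C=C(Oc2c(OC)cc(Oc3c(OC)cc(OC)cc3OC)cc2OC)C(Oc2cc(OC)c(Oc3cc(OC)c(OC)c(OC)c3Oc3cc(OC)c(Oc4cc(OC)c(OC)c(OC)c4Oc4cc(OC)cc(OC)c4)c(OC)c3)c(OC)c2)=C(OC)C1OC | intermediate
49 | octamer phenol A–H (ring F 4-OH free; all nineteen other oxygens OMe) | COc1cc(OC)cc(Oc2c(Oc3c(OC)cc(Oc4c(Oc5c(OC)cc(Oc6c(Oc7c(OC)cc(Oc8c(OC)cc(OC)cc8OC)cc7OC)cc(O)c(OC)c6OC)cc5OC)cc(OC)c(OC)c4OC)cc3OC)cc(OC)c(OC)c2OC)c1 | intermediate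
50 | CNP0319661.0 (octamer A–H with twenty free hydroxyls) | Oc1cc(O)cc(Oc2c(Oc3c(O)cc(Oc4c(Oc5c(O)cc(Oc6c(Oc7c(O)cc(Oc8c(O)cc(O)cc8O)cc7O)cc(O)c(O)c6O)cc5O)cc(O)c(O)c4O)cc3O)cc(O)c(O)c2O)c1 | target

**Totals and risks**

Total step count: 28. Longest linear sequence: 19 steps (steps 1–5, 10–21, 27, 28).

Steps most likely to fail:

1. Step 10 (the same risk recurs in steps 16 and 27). The terminal aryl ynol ether may self-condense, or the electron-rich vinylketene may dimerise, faster than the two partners meet in the [2+2] step. Fallback: setting out from 12, the n-BuLi treatment of step 9 is quenched with Me3SiCl instead of water, so that acetylide 14 is trapped as {[4-(benzyloxy)-2,6-dimethoxyphenoxy]ethynyl}trimethylsilane F1. This capped ynol ether should be thermally more robust, and the β-silicon effect should reinforce the same polarisation. Heating F1 with 7 in toluene should give 5-[4-(benzyloxy)-2,6-dimethoxyphenoxy]-4-(3,5-dimethoxyphenoxy)-2,3-dimethoxy-6-(trimethylsilyl)phenol F2 by the same cascade. Ipso-protodesilylation of the ortho-silyl phenol (Bu4NF, THF) comes back to the route at 20.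

2. Step 4 (the same risk recurs in steps 14 and 20). Hydride may add to the carbonyl next to C–OAr, or may displace the aryloxide by addition–elimination, so that the wrong regioisomer or a de-arylated product results. Fallback: setting out from 2 and two equivalents of 4 (i-Pr2NEt, CH2Cl2), the symmetrical 3,4-bis(3,5-dimethoxyphenoxy)cyclobut-3-ene-1,2-dione F3 is made, for which reduction raises no regiochemical question. LiAlH(O-t-Bu)3 should give 2,3-bis(3,5-dimethoxyphenoxy)-4-hydroxycyclobut-2-en-1-one F4, and Ag2O/MeI its methyl ether 2,3-bis(3,5-dimethoxyphenoxy)-4-methoxycyclobut-2-en-1-one F5. Vinylogous transesterification (MeOH, catalytic K2CO3, 0 °C) can only exchange the aryloxy group at the β-carbon of the enone. It therefore comes back to the route at 7 and returns one equivalent of 4.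

3. Step 28. Cleavage of nineteen methyl ethers may stop short, and the partly deprotected polyphenols may oxidise and streak during purification, so that the free target cannot be separated. Fallback: setting out from 49, the crude BBr3 product is peracetylated (Ac2O, pyridine, DMAP) to the icosaacetate of 50 F6, which is stable to air and silica and can be separated from acetates of incompletely demethylated material (these are recycled through BBr3). Zemplén deacetylation (catalytic NaOMe, MeOH, Ar, then acidic resin) comes back to the route at 50.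

**Further compounds**

F1 | step 10 | {[4-(benzyloxy)-2,6-dimethoxyphenoxy]ethynyl}trimethylsilane | C[Si](C)(C)C#COc1c(OC)cc(OCc2ccccc2)cc1OC
F2 | step 10 | 5-[4-(benzyloxy)-2,6-dimethoxyphenoxy]-4-(3,5-dimethoxyphenoxy)-2,3-dimethoxy-6-(trimethylsilyl)phenol | COc1cc(OC)cc(Oc2c(Oc3c(OC)cc(OCc4ccccc4)cc3OC)c([Si](C)(C)C)c(O)c(OC)c2OC)c1
F3 | step 4 | 3,4-bis(3,5-dimethoxyphenoxy)cyclobut-3-ene-1,2-dione | COc1cc(OC)cc(OC2=C(Oc3cc(OC)cc(OC)c3)C(=O)C2=O)c1
F4 | step 4 | 2,3-bis(3,5-dimethoxyphenoxy)-4-hydroxycyclobut-2-en-1-one (racemic) | O=C1C(Oc2cc(OC)cc(OC)c2)=C(Oc2cc(OC)cc(OC)c2)C1O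
F5 | step 4 | 2,3-bis(3,5-dimethoxyphenoxy)-4-methoxycyclobut-2-en-1-one (racemic) | O=C1C(Oc2cc(OC)cc(OC)c2)=C(Oc2cc(OC)cc(OC)c2)C1OC
F6 | step 28 | icosaacetate of 50 (every hydroxyl as its acetate) | CC(=O)Oc1cc(OC(C)=O)cc(Oc2c(Oc3c(OC(C)=O)cc(Oc4c(Oc5c(OC(C)=O)cc(Oc6c(Oc7c(OC(C)=O)cc(Oc8c(OC(C)=O)cc(OC(C)=O)cc8OC(C)=O)cc7OC(C)=O)cc(OC(C)=O)c(OC(C)=O)c6OC(C)=O)cc5OC(C)=O)cc(OC(C)=O)c(OC(C)=O)c4OC(C)=O)cc3OC(C)=O)cc(OC(C)=O)c(OC(C)=O)c2OC(C)=O)c1
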